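**Retrosynthetic overview** (side chain numbered C1 = benzylic CH2 to C17 = CH3)
- Feature: the Z-alkene C11=C12 is a lone two-carbon unit held between two sp3 carbons, the doubly allylic C10 and C13. This is the pattern expected if acetylene is slotted between a C13 nucleophile and a C10 electrophile.
- Key disconnection (C12–C13 and C10–C11, one pot): a C13–C17 lithium dialkylcuprate carbometalates acetylene. The resulting (Z)-alkenylcuprate is alkylated by the C1–C10 aryl-decynyl propargylic bromide, and C8≡C9 travels on as a masked Z-alkene.
- Fragments: (S)-propylene oxide (brings C16 as S) plus vinyl Grignard gives the silyl ether, then the alcohol, then the iodide. Bis-MOM 5-bromoresorcinol plus 1,7-dibromoheptane (aryl–C1) plus propargyl alcohol dianion (C7–C8) gives the bromide.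
- End game: Lindlar semi-hydrogenation of C8≡C9, then acidic removal of all three protecting groups. No ring is formed in the route; the only ring, the resorcinol arene, is bought.

Key step: step 9

Assumption: in step 9 the propargylic bromide is the limiting component and only one of the two alkenyl ligands on copper is counted as transferred. The second ligand is given up as the terminal alkene at the quench.

Step 1
Reactants: 1 (S)-propylene oxide; 2 vinylmagnesium bromide
Product: 3 (2S)-pent-4-en-2-ol
Conditions: CuI (10 mol %), THF, −30 → 0 °C; then H2O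
Reagents that add atoms: none
Why: Copper-catalysed Grignard opening of a terminal epoxide is an SN2 attack at the unsubstituted CH2, so the C16–O bond is never touched and the S configuration bought with 1 is carried over unchanged.

Step 2
Reactants: 3 (2S)-pent-4-en-2-ol
Product: 4 tert-butyldimethyl[(2S)-pent-4-en-2-yloxy]silane
Conditions: TBSCl, imidazole, DMF, rt
Reagents that add atoms: tert-butyldimethylsilyl chloride CC(C)(C)[Si](C)(C)Cl
Why: Imidazole-promoted silylation of a secondary alcohol forms only an O–Si bond, so C16 keeps its configuration and the volatile alcohol becomes a base-stable ether that is easy to handle.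

Step 3
Reactants: 4 tert-butyldimethyl[(2S)-pent-4-en-2-yloxy]silane
Product: 6 (4S)-4-(tert-butyldimethylsilyloxy)pentan-1-ol, via B-alkyl-9-BBN 5 (not isolated)
Conditions: 9-BBN, THF, 0 °C → rt; then 3 M NaOH, 30 % H2O2, 0 °C → rt
Reagents that add atoms: hydrogen peroxide OO (oxygen of the new OH); 9-BBN B1C2CCCC1CCC2 (boron framework, in 5 only)
Why: In this Brown hydroboration–oxidation the bulky borane places boron on the terminal carbon of the monosubstituted alkene, and alkaline peroxide converts the C–B bond into the primary alcohol without harming the silyl ether.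

Step 4
Reactants: 6 (4S)-4-(tert-butyldimethylsilyloxy)pentan-1-ol
Product: 7 tert-butyl{[(2S)-5-iodopentan-2-yl]oxy}dimethylsilane
Conditions: I2, PPh3, imidazole, CH2Cl2, 0 °C → rt
Reagents that add atoms: iodine II
Why: Appel-type iodination displaces the primary alkoxyphosphonium ion with iodide by SN2, while imidazole keeps the medium non-acidic for the silyl ether.

Step 5
Reactants: 8 5-bromoresorcinol
Product: 9 1-bromo-3,5-bis(methoxymethoxy)benzene
Conditions: MOMCl (2.6 equiv), i-Pr2NEt (3 equiv), CH2Cl2, 0 °C → rt
Reagents that add atoms: chloromethyl methyl ether COCCl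
Why: Williamson-type O-alkylation of both phenols with the reactive chloromethyl ether installs acetal groups that tolerate Grignard, organolithium and cuprate reagents and fall in acid at the end.

Step 6
Reactants: 9 1-bromo-3,5-bis(methoxymethoxy)benzene; 10 1,7-dibromoheptane
Product: 12 1-(7-bromoheptyl)-3,5-bis(methoxymethoxy)benzene, via aryl Grignard reagent 11 (not isolated)
Conditions: Mg, THF, 50 °C; then slow addition to 10 (4 equiv), Li2CuCl4 (5 mol %), THF, 0 °C → rt
Reagents that add atoms: magnesium [Mg] (in 11 only)
Why: This is a Kochi-type copper-catalysed cross-coupling of an aryl Grignard reagent with a primary alkyl bromide, and slow inverse addition into excess dibromide should hold the reaction at monosubstitution.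

Step 7
Reactants: 12 1-(7-bromoheptyl)-3,5-bis(methoxymethoxy)benzene; 13 propargyl alcohol
Product: 15 10-[3,5-bis(methoxymethoxy)phenyl]dec-2-yn-1-ol, via dilithio propargyl alcohol 14 (not isolated)
Conditions: 13 (2 equiv), n-BuLi (4 equiv), THF–DMPU, −78 → 0 °C; then 12, 0 °C → rt; H2O
Reagents that add atoms: n-butyllithium [Li]CCCC (lithium, in 14 only)
Why: Acetylide alkylation of the C,O-dianion takes place at the more nucleophilic carbon terminus by SN2 on the primary bromide in a dipolar co-solvent, which brings in C8–C10 with the hydroxyl already free.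

Step 8
Reactants: 15 10-[3,5-bis(methoxymethoxy)phenyl]dec-2-yn-1-ol
Product: 16 1-(10-bromodec-8-ynyl)-3,5-bis(methoxymethoxy)benzene
Conditions: CBr4, PPh3, CH2Cl2, 0 °C
Reagents that add atoms: carbon tetrabromide BrC(Br)(Br)Br
Why: The Appel bromination runs under neutral conditions through an alkoxyphosphonium salt and SN2 attack of bromide, so the acetal groups and the alkyne are left alone.

Step 9
Reactants: 7 tert-butyl{[(2S)-5-iodopentan-2-yl]oxy}dimethylsilane; 17 acetylene; 16 1-(10-bromodec-8-ynyl)-3,5-bis(methoxymethoxy)benzene
Product: 21 1-[(11Z,16S)-16-(tert-butyldimethylsilyloxy)heptadec-11-en-8-ynyl]-3,5-bis(methoxymethoxy)benzene, via alkyllithium 18 (not isolated), via lithium dialkylcuprate 19 (not isolated), via lithium (Z)-dialkenylcuprate 20 (not isolated)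
Conditions: 7 (2.2 equiv), t-BuLi (4.4 equiv), Et2O–pentane, −78 °C; CuBr(SMe2) (1.1 equiv), −40 °C; HC≡CH (2.2 equiv, measured), −50 → −25 °C, Ar purge; P(OEt)3, HMPA, then 16 (1.0 equiv) in THF, −40 → 0 °C; aq NH4Cl
Reagents that add atoms: tert-butyllithium [Li]C(C)(C)C (lithium, in 18–20 only); CuBr(SMe2) CSC.Br[Cu] (copper, in 19 and 20 only); nothing from either stays in 21
Why: The monovalent copper ate complex 19 binds acetylene and delivers each alkyl ligand and copper to the same side of the triple bond (concerted syn carbocupration), which forms C12–C13 and leaves copper on C11 cis to the new chain in 20. The configurationally stable alkenyl–copper bond then attacks the primary propargylic carbon C10 of 16 (SN2-type oxidative addition to a trivalent copper species, then reductive elimination with retention at C11), which forms C10–C11 and fixes C11=C12 as Z without any reduction. The closest known reaction type is the Normant-type carbocupration of acetylene by lithium dialkylcuprates followed by alkylation of the (Z)-dialkenylcuprate with reactive halides in the presence of P(OEt)3 and HMPA. No ring is closed and no stereocentre is created; C16 is a remote spectator whose silyl ether neither quenches nor ties up the cuprate, and the only new stereo-element, the alkene geometry, follows from syn addition plus retention. Three selectivities are needed: addition instead of deprotonation of acetylene (secured by Et2O as solvent and a lithium cuprate kept at or below −25 °C), one insertion per C–Cu bond (secured by the measured acetylene charge, the purge and the low temperature, since an alkenylcuprate adds to a second acetylene only near 0 °C), and direct substitution at C10 instead of SN2′ attack at C8. The last is favoured because C10 is an unhindered CH2 whereas C8 carries the heptyl chain, because the ate complex is kept in excess so that the neutral alkenylcopper left after the first transfer need not react, and because the phosphite–HMPA medium lets the alkylation run between −40 and 0 °C.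

Step 10
Reactants: 21 1-[(11Z,16S)-16-(tert-butyldimethylsilyloxy)heptadec-11-en-8-ynyl]-3,5-bis(methoxymethoxy)benzene
Product: 22 1-[(8Z,11Z,16S)-16-(tert-butyldimethylsilyloxy)heptadeca-8,11-dienyl]-3,5-bis(methoxymethoxy)benzene
Conditions: H2 (1 atm), Lindlar catalyst (Pd on CaCO3 poisoned with Pb(OAc)2), quinoline, hexane–EtOAc, rt, stopped after 1 equiv H2
Reagents that add atoms: none
Why: Lindlar semi-hydrogenation adds H2 syn to the adsorbed alkyne, which binds the poisoned palladium surface much more strongly than the disubstituted C11=C12 alkene, so C8≡C9 should become the second Z-alkene while the first is left alone.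

Step 11
Reactants: 22 1-[(8Z,11Z,16S)-16-(tert-butyldimethylsilyloxy)heptadeca-8,11-dienyl]-3,5-bis(methoxymethoxy)benzene
Product: 23 Hansfordiol D, 5-[(8Z,11Z,16S)-16-hydroxyheptadeca-8,11-dienyl]benzene-1,3-diol
Conditions: HCl (1.25 M in MeOH), rt → 40 °C, Ar
Reagents that add atoms: none
Why: Acid-catalysed acetal exchange with methanol removes both aryl MOM ethers and methanolysis cleaves the secondary silyl ether in the same pot, while the C16–O bond is not broken and isolated Z-alkenes do not isomerise in dilute methanolic acid.

**Compound list**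
1 | (S)-propylene oxide | C[C@H]1CO1 | starting material
2 | vinylmagnesium bromide | C=C[Mg]Br | starting material
3 | (2S)-pent-4-en-2-ol | C[C@H](O)CC=C | intermediate
4 | tert-butyldimethyl[(2S)-pent-4-en-2-yloxy]silane | C[C@H](O[Si](C)(C)C(C)(C)C)CC=C | intermediate
5 | 9-[(4S)-4-(tert-butyldimethylsilyloxy)pentyl]-9-borabicyclo[3.3.1]nonane (in situ) | C[C@H](O[Si](C)(C)C(C)(C)C)CCCB1C2CCCC1CCC2 | intermediate
6 | (4S)-4-(tert-butyldimethylsilyloxy)pentan-1-ol | C[C@H](O[Si](C)(C)C(C)(C)C)CCCO | intermediate
7 | tert-butyl{[(2S)-5-iodopentan-2-yl]oxy}dimethylsilane | C[C@H](O[Si](C)(C)C(C)(C)C)CCCI | intermediate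
8 | 5-bromoresorcinol | Oc1cc(O)cc(Br)c1 | starting material
9 | 1-bromo-3,5-bis(methoxymethoxy)benzene | COCOc1cc(Br)cc(OCOC)c1 | intermediate
10 | 1,7-dibromoheptane | BrCCCCCCCBr | starting material
11 | 3,5-bis(methoxymethoxy)phenylmagnesium bromide (in situ) | COCOc1cc([Mg]Br)cc(OCOC)c1 | intermediate
12 | 1-(7-bromoheptyl)-3,5-bis(methoxymethoxy)benzene | BrCCCCCCCc1cc(OCOC)cc(OCOC)c1 | intermediate
13 | propargyl alcohol (prop-2-yn-1-ol) | OCC#C | starting material
14 | dilithium salt of prop-2-yn-1-ol (in situ) | [Li]OCC#C[Li] | intermediate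
15 | 10-[3,5-bis(methoxymethoxy)phenyl]dec-2-yn-1-ol | OCC#CCCCCCCCc1cc(OCOC)cc(OCOC)c1 | intermediate
16 | 1-(10-bromodec-8-ynyl)-3,5-bis(methoxymethoxy)benzene | BrCC#CCCCCCCCc1cc(OCOC)cc(OCOC)c1 | intermediate
17 | acetylene | C#C | starting material
18 | [(4S)-4-(tert-butyldimethylsilyloxy)pentyl]lithium (in situ) | C[C@H](O[Si](C)(C)C(C)(C)C)CCC[Li] | intermediate
19 | lithium bis[(4S)-4-(tert-butyldimethylsilyloxy)pentyl]cuprate (in situ) | [Li+].C[C@H](O[Si](C)(C)C(C)(C)C)CCC[Cu-]CCC[C@H](C)O[Si](C)(C)C(C)(C)C | intermediate
20 | lithium bis[(1Z,6S)-6-(tert-butyldimethylsilyloxy)hept-1-enyl]cuprate (in situ) | [Li+].C[C@H](O[Si](C)(C)C(C)(C)C)CCC/C=C\[Cu-]/C=C\CCC[C@H](C)O[Si](C)(C)C(C)(C)C | intermediate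
21 | 1-[(11Z,16S)-16-(tert-butyldimethylsilyloxy)heptadec-11-en-8-ynyl]-3,5-bis(methoxymethoxy)benzene | C[C@H](O[Si](C)(C)C(C)(C)C)CCC/C=C\CC#CCCCCCCCc1cc(OCOC)cc(OCOC)c1 | intermediate
22 | 1-[(8Z,11Z,16S)-16-(tert-butyldimethylsilyloxy)heptadeca-8,11-dienyl]-3,5-bis(methoxymethoxy)benzene | C[C@H](O[Si](C)(C)C(C)(C)C)CCC/C=C\C/C=C\CCCCCCCc1cc(OCOC)cc(OCOC)c1 | intermediate
23 | Hansfordiol D, 5-[(8Z,11Z,16S)-16-hydroxyheptadeca-8,11-dienyl]benzene-1,3-diol | C[C@H](O)CCC/C=C\C/C=C\CCCCCCCc1cc(O)cc(O)c1 | target

**Total step count:** 11
**Longest linear sequence:** 7 steps (1, 2, 3, 4, 9, 10, 11 or 5, 6, 7, 8, 9, 10, 11)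

**Steps most likely to fail**

1. Step 9.
- The main hazard is attack of the alkenylcuprate at the distal alkyne carbon C8 (SN2′ course) in competition with direct displacement at C10.
- Lesser hazards are deprotonation or double insertion of acetylene, and O-to-C silyl migration in the alkyllithium before transmetalation.
- The fallback sets out from 7 and 16 and returns at 22. Iodide 7 is treated with lithium acetylide–ethylenediamine complex in DMSO at rt to give tert-butyl[(2S)-hept-6-yn-2-yloxy]dimethylsilane F1.
- F1 is coupled with bromide 16 under CuI, NaI and Cs2CO3 in DMF at rt. This is the classical skipped-diyne coupling, which takes place at the CH2 carbon, and it gives 1-[(16S)-16-(tert-butyldimethylsilyloxy)heptadeca-8,11-diynyl]-3,5-bis(methoxymethoxy)benzene F2.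
- Semi-hydrogenation of both triple bonds over Lindlar catalyst (Pd on CaCO3 poisoned with Pb(OAc)2) with quinoline then leads to 22, so that both Z-alkenes come from alkyne reduction.

2. Step 10.
- The risks are over-reduction, Z-to-E isomerisation or double-bond migration of the skipped diene on palladium, and stalling through catalyst poisoning by traces of sulfide, phosphite or copper carried over from step 9.
- The fallback sets out from 21 and returns at 22 and replaces catalytic hydrogenation by stoichiometric hydroboration–protonolysis.
- Dicyclohexylborane (1.05 equiv, THF, 0 °C) adds syn to C8≡C9 much faster than to the Z-disubstituted alkene. It gives the C8-dicyclohexylboryl diene F3 and the C9-dicyclohexylboryl diene F4.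
- Both are protonolysed by AcOH at rt with retention of geometry to the same Z-alkene 22.

3. Step 6.
- The risks are sluggish magnesium insertion into the electron-rich bromide, homocoupling of the Grignard reagent, and double substitution of the dibromide.
- The fallback sets out from 9 and returns at 12. Commercial 7-bromohept-1-ene is hydroborated with 9-BBN in THF to 9-(7-bromoheptyl)-9-borabicyclo[3.3.1]nonane F5.
- F5 is cross-coupled with aryl bromide 9 under PdCl2(dppf), K3PO4, DMF–THF, 50 °C (B-alkyl Suzuki–Miyaura coupling). Zerovalent palladium inserts into the aryl C–Br bond and leaves the primary alkyl bromide untouched.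

**Further compounds**
F1 | step 9 | tert-butyl[(2S)-hept-6-yn-2-yloxy]dimethylsilane | C[C@H](O[Si](C)(C)C(C)(C)C)CCCC#C
F2 | step 9 | 1-[(16S)-16-(tert-butyldimethylsilyloxy)heptadeca-8,11-diynyl]-3,5-bis(methoxymethoxy)benzene | C[C@H](O[Si](C)(C)C(C)(C)C)CCCC#CCC#CCCCCCCCc1cc(OCOC)cc(OCOC)c1
F3 | step 10 | dicyclohexyl{(8Z,11Z,16S)-1-[3,5-bis(methoxymethoxy)phenyl]-16-(tert-butyldimethylsilyloxy)heptadeca-8,11-dien-8-yl}borane | C[C@H](O[Si](C)(C)C(C)(C)C)CCC/C=C\C/C=C(\CCCCCCCc1cc(OCOC)cc(OCOC)c1)B(C1CCCCC1)C1CCCCC1
F4 | step 10 | dicyclohexyl{(8Z,11Z,16S)-1-[3,5-bis(methoxymethoxy)phenyl]-16-(tert-butyldimethylsilyloxy)heptadeca-8,11-dien-9-yl}borane | C[C@H](O[Si](C)(C)C(C)(C)C)CCC/C=C\C/C(B(C1CCCCC1)C1CCCCC1)=C\CCCCCCCc1cc(OCOC)cc(OCOC)c1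
F5 | step 6 | 9-(7-bromoheptyl)-9-borabicyclo[3.3.1]nonane | BrCCCCCCCB1C2CCCC1CCC2
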